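**Retrosynthetic overview**
- Feature: ring C (O1–C2–C3–C4–C4a–C8a) of the dihydroflavonol, in which the bonds O1–C2 and C3–C4 join the A-ring fragment O1–C8a–C4a–C4 to the two-carbon unit C2–C3 that carries the B ring.
- Key disconnection: both bonds are cut as one inverse-demand oxa-[4+2] retron, giving the α-methoxy o-quinone methide of salicylaldehyde 7 (made in situ with trimethyl orthoformate 18) and the (E)-enol acetate 17; the C4 methoxy group is the latent C4 ketone.
- Fragments: 7 from 2,4,6-trihydroxybenzaldehyde by bis-MOM protection, O-prenylation and a para-Claisen (Claisen–Cope) shift; 17 from resorcinol by two directed ortho-metalations (geranyl, then CHO), boron-Wittig olefination and stereoretentive copper-mediated acyloxylation.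
- Endgame: C4–OMe to C4–OH to C4=O, then one acidic methanolysis removes the four MOM groups and the acetate.
- Ring order: rings A and B are bought as arenes; ring C is the only ring formed (step 10).

Key step: step 10

Remark: flavonoid numbering is used for ring C; prenyl = 3-methylbut-2-en-1-yl, geranyl = (2E)-3,7-dimethylocta-2,6-dien-1-yl, MOM = methoxymethyl.
Assumption: the ester on the enol oxygen is the acetate, so that it leaves in the closing acidic methanolysis and no base is needed once the epimerisable C4 ketone is present.
Assumption: the sense of induction of the chiral acid in step 10 is not predicted; the catalyst enantiomer that delivers (2R,3S)-21 is to be fixed by a screen.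

**Route**

Step 1
Reactants: 1 2,4,6-trihydroxybenzaldehyde
Product: 2 2-hydroxy-4,6-bis(methoxymethoxy)benzaldehyde
Conditions: MOMCl (2.2 equiv), i-Pr2NEt, CH2Cl2, 0 °C to rt
Reagents that add atoms: chloromethyl methyl ether, COCCl
Why: O-alkylation of the two more acidic, less hindered phenols, the last ortho OH being held back by its hydrogen bond to the formyl group.

Step 2
Reactants: 2 2-hydroxy-4,6-bis(methoxymethoxy)benzaldehyde; 3 prenyl bromide
Product: 4 2,4-bis(methoxymethoxy)-6-(prenyloxy)benzaldehyde
Conditions: K2CO3, DMF, rt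
Reagents that add atoms: none
Why: Williamson etherification of the remaining phenol with an allylic bromide under mild carbonate conditions that leave the aldehyde and the MOM ethers alone.

Step 3
Reactants: 4 2,4-bis(methoxymethoxy)-6-(prenyloxy)benzaldehyde
Product: 7 6-hydroxy-2,4-bis(methoxymethoxy)-3-prenylbenzaldehyde, via ortho-dienone 5 (not isolated), via para-dienone 6 (not isolated)
Conditions: PhNEt2, 195 °C, sealed tube, Ar
Reagents that add atoms: none
Why: Aromatic Claisen rearrangement to the free ortho carbon followed by Cope shift of the congested 1,1-dimethylallyl group to the para carbon and tautomerisation (tandem Claisen–Cope, "para-Claisen"), which places an unrearranged prenyl group between the two MOM ethers and returns the phenol next to the formyl group.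

Step 4
Reactants: 8 resorcinol
Product: 9 1,3-bis(methoxymethoxy)benzene
Conditions: NaH, MOMCl, DMF, 0 °C to rt
Reagents that add atoms: chloromethyl methyl ether, COCCl
Why: Double O-alkylation of the bis-phenoxide; the MOM ethers serve as protecting groups and as ortho-directing groups for the next two steps.

Step 5
Reactants: 9 1,3-bis(methoxymethoxy)benzene; 10 geranyl bromide
Product: 12 2-geranyl-1,3-bis(methoxymethoxy)benzene, via aryllithium 11 (not isolated)
Conditions: n-BuLi, THF, 0 °C to rt; CuI (10 mol%), then 10, −40 °C to rt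
Reagents that add atoms: none
Why: Directed ortho-metalation at C2, the position flanked by both MOM ethers, and copper-catalysed SN2 allylation of the aryllithium, which keeps the allyl unit unrearranged and the 2E alkene intact.

Step 6
Reactants: 12 2-geranyl-1,3-bis(methoxymethoxy)benzene
Product: 14 3-geranyl-2,4-bis(methoxymethoxy)benzaldehyde, via aryllithium 13 (not isolated)
Conditions: n-BuLi, TMEDA, THF, 0 °C; DMF, 0 °C to rt; aq. NH4Cl
Reagents that add atoms: N,N-dimethylformamide, CN(C)C=O
Why: Second directed ortho-metalation next to a MOM ether (the two open ortho positions are equivalent) and formylation of the aryllithium with DMF.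

Step 7
Reactants: 14 3-geranyl-2,4-bis(methoxymethoxy)benzaldehyde
Product: 15 2-[(E)-2-(3-geranyl-2,4-bis(methoxymethoxy)phenyl)vinyl]-4,4,5,5-tetramethyl-1,3,2-dioxaborolane
Conditions: CH2(Bpin)2, LiTMP, THF, 0 °C; then 14, −78 °C to rt
Reagents that add atoms: bis(pinacolboryl)methane, CC1(C)OB(CB2OC(C)(C)C(C)(C)O2)OC1(C)C
Why: Boron-Wittig olefination, in which the α-boryl carbanion adds to the aldehyde and syn-elimination of borate gives the 1,2-disubstituted alkenylboronate with high E selectivity under non-acidic conditions.

Step 8
Reactants: 15 the (E)-alkenyl pinacol boronate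
Product: 16 potassium (E)-[2-(3-geranyl-2,4-bis(methoxymethoxy)phenyl)vinyl]trifluoroborate
Conditions: KHF2, MeOH/H2O, rt
Reagents that add atoms: potassium hydrogen difluoride, [K+].F.[F-]
Why: Ligand exchange at boron with bifluoride gives the trifluoroborate needed for the copper coupling, with the alkene geometry untouched.

Step 9
Reactants: 16 the potassium (E)-alkenyltrifluoroborate
Product: 17 (E)-2-[3-geranyl-2,4-bis(methoxymethoxy)phenyl]vinyl acetate
Conditions: AcOH, CuBr (10 mol%), DMAP (20 mol%), 4 Å MS, O2 (1 atm), MeCN, 60 °C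
Reagents that add atoms: acetic acid, CC(=O)O
Why: Copper-catalysed oxidative C–O coupling (Chan–Lam type) of an alkenyltrifluoroborate with a carboxylic acid, which goes with retention of alkene geometry and so gives the (E)-enol ester without an enolate acylation of uncertain E/Z outcome.

Step 10
Reactants: 7 6-hydroxy-2,4-bis(methoxymethoxy)-3-prenylbenzaldehyde; 17 (E)-2-[3-geranyl-2,4-bis(methoxymethoxy)phenyl]vinyl acetate; 18 trimethyl orthoformate
Product: 21 (2R,3S,4R)-2-[3-geranyl-2,4-bis(methoxymethoxy)phenyl]-4-methoxy-5,7-bis(methoxymethoxy)-6-prenylchroman-3-yl acetate, via dimethyl acetal 19 (not isolated), via methoxy quinone methide 20 (not isolated)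
Conditions: chiral BINOL-derived N-triflylphosphoramide (5 mol%), 7 and HC(OMe)3 (1.5 equiv), toluene, 0 °C; then 17, −20 °C
Reagents that add atoms: none
Why: Proposed new method: the acid converts 7 and the orthoformate into acetal 19, which ionises to the α-methoxy o-quinone methide 20 (present as its O-protonated oxocarbenium paired with the chiral anion); the alkene of 17 attacks C4 through its acetoxy-bearing carbon and O1 then collapses on the benzylic carbon, a polar asynchronous inverse-demand oxa-[4+2] whose closest known relatives are the chiral Brønsted acid catalysed o-quinone methide/styrene cycloadditions to 2-arylchromans and the achiral acid three-component salicylaldehyde–orthoformate–alkene chroman synthesis. Ring C is closed as a six-membered dihydropyran by [4+2] annulation of the four-atom unit O1–C8a–C4a–C4 with the two-atom unit C3–C2, C3–C4 forming ahead of O1–C2. C2 and C3 come out trans because both new bonds form on one face of the E alkene, and their absolute sense (2R,3S) is imposed by the chiral anion, which binds the phenolic OH and shields one face of the cation. C4 follows from the endo/exo approach and from acid-mediated epimerisation and need not be controlled, because it becomes the carbonyl carbon. The step needs regioselectivity (aryl at C2, oxygen at C3), and the 2,4-bis(alkoxy)phenyl group secures it by stabilising positive charge at C2 far better than the weakly donating acetoxy group could at C3.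

Step 11
Reactants: 21 the 4-methoxyflavan-3-yl acetate
Product: 22 (2R,3S)-2-[3-geranyl-2,4-bis(methoxymethoxy)phenyl]-4-hydroxy-5,7-bis(methoxymethoxy)-6-prenylchroman-3-yl acetate (C4 epimer mixture)
Conditions: Yb(OTf)3 (10 mol%), THF/H2O (4:1), rt
Reagents that add atoms: water, O
Why: SN1 solvolysis, in which the benzylic methyl ether lying ortho/para to three ring oxygens is ionised by a mild water-tolerant Lewis acid and the cation is captured by water; the new C4 carbinol centre forms as an epimer mixture that the next oxidation erases.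

Step 12
Reactants: 22 the flavan-4-ol 3-acetate
Product: 23 (2R,3R)-2-[3-geranyl-2,4-bis(methoxymethoxy)phenyl]-5,7-bis(methoxymethoxy)-4-oxo-6-prenylchroman-3-yl acetate
Conditions: Dess–Martin periodinane, NaHCO3, CH2Cl2, 0 °C to rt
Reagents that add atoms: none
Why: Dess–Martin oxidation of the secondary benzylic alcohol, on which both C4 epimers converge and whose buffered, non-basic medium leaves C2 and C3 untouched (the change of the C3 descriptor from S to R is a priority change only).

Step 13
Reactants: 23 the protected 3-acetoxyflavanone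
Product: 24 (2R,3R)-2-(3-geranyl-2,4-dihydroxyphenyl)-3,5,7-trihydroxy-6-prenylchroman-4-one (CNP0166115.1)
Conditions: HCl (3 M in MeOH), 40 °C
Reagents that add atoms: none
Why: Acid-catalysed transacetalisation of the four aryl MOM ethers to methanol together with acid-catalysed methanolysis of the α-keto acetate; no base is used, so the trans C2/C3 centres are not epimerised through enolate or ring-opening pathways.

**Compound list**
1 | 2,4,6-trihydroxybenzaldehyde | O=Cc1c(O)cc(O)cc1O | starting material
2 | 2-hydroxy-4,6-bis(methoxymethoxy)benzaldehyde | O=Cc1c(O)cc(OCOC)cc1OCOC | intermediate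
3 | prenyl bromide (1-bromo-3-methylbut-2-ene) | CC(C)=CCBr | starting material
4 | 2,4-bis(methoxymethoxy)-6-(prenyloxy)benzaldehyde | O=Cc1c(OCC=C(C)C)cc(OCOC)cc1OCOC | intermediate
5 | ortho-dienone: 3,5-bis(methoxymethoxy)-6-(2-methylbut-3-en-2-yl)-2-formylcyclohexa-2,4-dienone (not isolated) | O=CC1=C(OCOC)C=C(OCOC)C(C(C)(C)C=C)C1=O | intermediate
6 | para-dienone: 3,5-bis(methoxymethoxy)-4-prenyl-2-formylcyclohexa-2,5-dienone (not isolated) | O=CC1=C(OCOC)C(CC=C(C)C)C(OCOC)=CC1=O | intermediate
7 | 6-hydroxy-2,4-bis(methoxymethoxy)-3-prenylbenzaldehyde | O=Cc1c(O)cc(OCOC)c(CC=C(C)C)c1OCOC | intermediate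
8 | resorcinol | Oc1cccc(O)c1 | starting material
9 | 1,3-bis(methoxymethoxy)benzene | COCOc1cccc(OCOC)c1 | intermediate
10 | geranyl bromide | CC(C)=CCC/C(C)=C/CBr | starting material
11 | 2,6-bis(methoxymethoxy)phenyllithium (not isolated) | [Li]c1c(OCOC)cccc1OCOC | intermediate
12 | 2-geranyl-1,3-bis(methoxymethoxy)benzene | CC(C)=CCC/C(C)=C/Cc1c(OCOC)cccc1OCOC | intermediate
13 | 3-geranyl-2,4-bis(methoxymethoxy)phenyllithium (not isolated) | CC(C)=CCC/C(C)=C/Cc1c(OCOC)ccc([Li])c1OCOC | intermediate
14 | 3-geranyl-2,4-bis(methoxymethoxy)benzaldehyde | CC(C)=CCC/C(C)=C/Cc1c(OCOC)ccc(C=O)c1OCOC | intermediate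
15 | 2-[(E)-2-(3-geranyl-2,4-bis(methoxymethoxy)phenyl)vinyl]-4,4,5,5-tetramethyl-1,3,2-dioxaborolane | CC(C)=CCC/C(C)=C/Cc1c(OCOC)ccc(/C=C/B2OC(C)(C)C(C)(C)O2)c1OCOC | intermediate
16 | potassium (E)-[2-(3-geranyl-2,4-bis(methoxymethoxy)phenyl)vinyl]trifluoroborate | CC(C)=CCC/C(C)=C/Cc1c(OCOC)ccc(/C=C/[B-](F)(F)F)c1OCOC.[K+] | intermediate
17 | (E)-2-[3-geranyl-2,4-bis(methoxymethoxy)phenyl]vinyl acetate | CC(C)=CCC/C(C)=C/Cc1c(OCOC)ccc(/C=C/OC(C)=O)c1OCOC | intermediate
18 | trimethyl orthoformate | COC(OC)OC | starting material
19 | 2-(dimethoxymethyl)-3,5-bis(methoxymethoxy)-4-prenylphenol (not isolated) | COC(OC)c1c(O)cc(OCOC)c(CC=C(C)C)c1OCOC | intermediate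
20 | 6-(methoxymethylidene)-3,5-bis(methoxymethoxy)-4-prenylcyclohexa-2,4-dien-1-one, the α-methoxy o-quinone methide (not isolated) | COC=C1C(=O)C=C(OCOC)C(CC=C(C)C)=C1OCOC | intermediate
21 | (2R,3S,4R)-2-[3-geranyl-2,4-bis(methoxymethoxy)phenyl]-4-methoxy-5,7-bis(methoxymethoxy)-6-prenylchroman-3-yl acetate (2,3-trans; the C4 epimer is equally usable) | CC(C)=CCC/C(C)=C/Cc1c(OCOC)ccc([C@H]2Oc3cc(OCOC)c(CC=C(C)C)c(OCOC)c3[C@@H](OC)[C@@H]2OC(C)=O)c1OCOC | intermediate
22 | (2R,3S)-2-[3-geranyl-2,4-bis(methoxymethoxy)phenyl]-4-hydroxy-5,7-bis(methoxymethoxy)-6-prenylchroman-3-yl acetate (C4 epimer mixture) | CC(C)=CCC/C(C)=C/Cc1c(OCOC)ccc([C@H]2Oc3cc(OCOC)c(CC=C(C)C)c(OCOC)c3C(O)[C@@H]2OC(C)=O)c1OCOC | intermediate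
23 | (2R,3R)-2-[3-geranyl-2,4-bis(methoxymethoxy)phenyl]-5,7-bis(methoxymethoxy)-4-oxo-6-prenylchroman-3-yl acetate | CC(C)=CCC/C(C)=C/Cc1c(OCOC)ccc([C@H]2Oc3cc(OCOC)c(CC=C(C)C)c(OCOC)c3C(=O)[C@@H]2OC(C)=O)c1OCOC | intermediate
24 | (2R,3R)-2-(3-geranyl-2,4-dihydroxyphenyl)-3,5,7-trihydroxy-6-prenylchroman-4-one | CC(C)=CCC/C(C)=C/Cc1c(O)ccc([C@H]2Oc3cc(O)c(CC=C(C)C)c(O)c3C(=O)[C@@H]2O)c1O | target

**Count and risks**
Total: 13 steps. Longest linear sequence: 10 steps (steps 4–13, from resorcinol 8).

1. Step 10 (carries the label).
   - What may go wrong: attack of the alkene through its aryl-bearing carbon (reversed regiochemistry); insufficient facial discrimination by the chiral anion; acid-promoted addition of the liberated methanol to the enol acetate; alkylation of the free C8 position of a second A ring by the cation.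
   - Fallback (known chemistry, chalcone epoxide route): it sets out from 7 and 14 and builds ring C by epoxide opening instead of cycloaddition. The free phenol of 7 would be protected with dihydropyran/PPTS as the tetrahydropyranyl ether F1. Methylmagnesium bromide would give the benzylic carbinol F2, and Dess–Martin oxidation the acetophenone F3. Claisen–Schmidt condensation of F3 with 14 (KOH, EtOH) would give the (E)-chalcone F4. Juliá–Colonna epoxidation (poly-L-leucine, urea–H2O2, DBU, THF) attacks only the enone, not the prenyl or geranyl alkenes, and should give the (αR,βS)-epoxide F5, as poly-L-leucine does for the parent chalcone. Methanolic HCl, first at rt and then at 40 °C, would cleave the THP acetal well before the MOM ethers. That phenol alone would then open the epoxide at the benzylic carbon with inversion (αR becomes 3R, βS becomes 2R, 2,3-trans), which fixes the 6-prenyl regiochemistry. The MOM groups would fall last, and the sequence comes back to the route at 24.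

2. Step 13.
   - What may go wrong: acid-induced cyclisation of the prenyl and geranyl chains onto the neighbouring phenols as they are unmasked; slow methanolysis of the acetate that forces harsher conditions; B-ring-assisted opening of the C2–O1 bond with loss of the trans relationship.
   - Fallback: it sets out from 23 and separates the two deprotections. The MOM ethers would be removed under aprotic conditions with ZnBr2/n-PrSH (CH2Cl2, 0 °C, minutes), which spares esters, to give the (2R,3R)-3-O-acetyl dihydroflavonol F6. The acetate of F6 would then be methanolysed alone with dilute methanolic HCl (about 0.2 M) at rt, far milder than MOM cleavage requires, and the sequence returns to the route at 24.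

3. Step 11.
   - What may go wrong: the C4 cation may lose the C3 proton (flav-3-ene formation), be captured by the electron-rich C8 of a second molecule, or be bridged by the neighbouring acetate so that the acetyl group migrates to O4.
   - Fallback: it sets out from 21 and replaces the solvolysis/oxidation pair by a direct oxidation that needs no free carbinol. DDQ in CH2Cl2/pH 7 buffer would abstract the C4 hydride, which is activated by both the methoxy group and the trioxygenated ring, and water would add to the resulting methoxy-oxocarbenium ion. The hemiketal loses methanol, so the sequence comes back to the route at 23 without any new compound (F0).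

**Further compounds**
F1 | step 10 | 2,4-bis(methoxymethoxy)-3-prenyl-6-(tetrahydro-2H-pyran-2-yloxy)benzaldehyde | O=Cc1c(OC2CCCCO2)cc(OCOC)c(CC=C(C)C)c1OCOC
F2 | step 10 | 1-[2,4-bis(methoxymethoxy)-3-prenyl-6-(tetrahydro-2H-pyran-2-yloxy)phenyl]ethanol | CC(O)c1c(OC2CCCCO2)cc(OCOC)c(CC=C(C)C)c1OCOC
F3 | step 10 | 1-[2,4-bis(methoxymethoxy)-3-prenyl-6-(tetrahydro-2H-pyran-2-yloxy)phenyl]ethanone | CC(=O)c1c(OC2CCCCO2)cc(OCOC)c(CC=C(C)C)c1OCOC
F4 | step 10 | (E)-3-[3-geranyl-2,4-bis(methoxymethoxy)phenyl]-1-[2,4-bis(methoxymethoxy)-3-prenyl-6-(tetrahydro-2H-pyran-2-yloxy)phenyl]prop-2-en-1-one | CC(C)=CCC/C(C)=C/Cc1c(OCOC)ccc(/C=C/C(=O)c2c(OC3CCCCO3)cc(OCOC)c(CC=C(C)C)c2OCOC)c1OCOC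
F5 | step 10 | [(2R,3S)-3-(3-geranyl-2,4-bis(methoxymethoxy)phenyl)oxiran-2-yl][2,4-bis(methoxymethoxy)-3-prenyl-6-(tetrahydro-2H-pyran-2-yloxy)phenyl]methanone | CC(C)=CCC/C(C)=C/Cc1c(OCOC)ccc([C@@H]2O[C@H]2C(=O)c2c(OC3CCCCO3)cc(OCOC)c(CC=C(C)C)c2OCOC)c1OCOC
F6 | step 13 | (2R,3R)-2-(3-geranyl-2,4-dihydroxyphenyl)-5,7-dihydroxy-4-oxo-6-prenylchroman-3-yl acetate | CC(C)=CCC/C(C)=C/Cc1c(O)ccc([C@H]2Oc3cc(O)c(CC=C(C)C)c(O)c3C(=O)[C@@H]2OC(C)=O)c1O
F0 | step 11 | none | none
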